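**Plan**

- Retrosynthesis: remove the two MOM ethers and the TIPS ether, then cut C3–C4 of the dihydropyranone ring. The C4(=O)–C3(OH) α-ketol is a benzoin retron, so this cut gives the achiral keto-aldehyde 13.
- Next cuts: the O1–C2 aryl ether (→ salicylaldehyde 2 + α-chloroketone 12), then the side chain and the prenyl group of the B ring (→ 2,4-dimethoxyphenol).
- Forward: the B ring is silylated, formylated, prenylated between its two methoxy groups and extended by one carbon to 12. Ether formation with 2 joins the two arenes. The pyranone ring closes last.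
- Enabling feature: C3 is a fully substituted carbinol carbon bonded directly to the C4 carbonyl, and C4 sits on the A ring ortho to the O1–C2 tether. C4 can therefore come from an aldehyde used as an acyl anion that adds to an aryl ketone (C3) in a six-membered closure.
- Stereochemistry: the only stereocentre (C3, S) is set in the ring-closing step by a chiral triazolylidene. Nothing afterwards can epimerise it, since C3 carries no hydrogen.

Key step: step 8

Assumption: the (5aS,10bR) antipode of the aminoindanol triazolium salt is written for step 8; since 13 is achiral the sense of induction rests on the catalyst alone, so the equally available (5aR,10bS) salt is substituted unchanged if Re-face attack (→ 3S) proves to need it.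

**Step 1**
Reactants: 1 2,4,6-trihydroxybenzaldehyde
Product: 2 2-hydroxy-4,6-bis(methoxymethoxy)benzaldehyde
Conditions: MOMCl (2.1 equiv), i-Pr2NEt (2.5 equiv), CH2Cl2, 0 °C → rt
Reagents that add atoms: chloromethyl methyl ether (MOMCl), COCCl
Why: O-alkylation should stop at the bis-ether because the third phenol is held in a hydrogen bond to the formyl oxygen, which leaves free exactly the OH needed in step 7.

**Step 2**
Reactants: 3 2,4-dimethoxyphenol
Product: 4 (2,4-dimethoxyphenoxy)triisopropylsilane
Conditions: TIPSCl, imidazole, DMF, rt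
Reagents that add atoms: triisopropylsilyl chloride, CC(C)[Si](Cl)(C(C)C)C(C)C
Why: Standard phenol silylation; the bulky TIPS ether is chosen because it tolerates organolithiums and does not direct metalation to its own ortho position.

**Step 3**
Reactants: 4 (2,4-dimethoxyphenoxy)triisopropylsilane
Product: 6 2,4-dimethoxy-5-(triisopropylsilyloxy)benzaldehyde, via aryl iminium chloride 5 (not isolated)
Conditions: POCl3 (1.3 equiv), DMF, 0 → 60 °C; then aq NaOAc, rt
Reagents that add atoms: N,N-dimethylformamide, CN(C)C=O (formyl carbon); water, O (carbonyl oxygen)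
Why: Vilsmeier–Haack formylation should attack the one ring position that is para to one methoxy group and ortho to the other (meta to OTIPS), and hydrolysis of iminium 5 releases the aldehyde.

**Step 4**
Reactants: 6 2,4-dimethoxy-5-(triisopropylsilyloxy)benzaldehyde
Product: 10 2,4-dimethoxy-3-(3-methylbut-2-en-1-yl)-5-(triisopropylsilyloxy)benzaldehyde, via lithium amino alkoxide 7 (not isolated), via 3-lithio amino alkoxide 8 (not isolated), via 3-prenyl amino alkoxide 9 (not isolated)
Conditions: N-methylpiperazine/n-BuLi (1.1 equiv), THF, −20 °C; n-BuLi (2.5 equiv), −20 °C; CuBr·SMe2 (20 mol %), prenyl bromide (3.5 equiv), −78 °C → rt; sat. aq NH4Cl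
Reagents that add atoms: 1-bromo-3-methylbut-2-ene (prenyl bromide), CC(C)=CCBr
Why: In situ protection of the aldehyde as an α-amino alkoxide followed by directed ortho-lithiation: with the weakly directing piperazide adduct the proton flanked by the two methoxy groups is the most activated site (the other ring H is shielded by OTIPS), the aryl metal is allylated at the primary carbon of prenyl bromide, and aqueous work-up returns the aldehyde.

**Step 5**
Reactants: 10 2,4-dimethoxy-3-(3-methylbut-2-en-1-yl)-5-(triisopropylsilyloxy)benzaldehyde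
Product: 11 rac-2-chloro-1-[2,4-dimethoxy-3-(3-methylbut-2-en-1-yl)-5-(triisopropylsilyloxy)phenyl]ethan-1-ol
Conditions: ICH2Cl (1.5 equiv), MeLi·LiBr (1.4 equiv), THF, −78 °C; AcOH, −78 °C
Reagents that add atoms: chloroiodomethane, ClCI
Why: Addition of chloromethyllithium (a lithium carbenoid made by I/Li exchange in the presence of the aldehyde, Barbier mode) to the formyl group, with cold acidic quench to hold the product at the chlorohydrin stage; the new carbinol centre is racemic and is erased in step 6.

**Step 6**
Reactants: 11 rac-2-chloro-1-[2,4-dimethoxy-3-(3-methylbut-2-en-1-yl)-5-(triisopropylsilyloxy)phenyl]ethan-1-ol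
Product: 12 2-chloro-1-[2,4-dimethoxy-3-(3-methylbut-2-en-1-yl)-5-(triisopropylsilyloxy)phenyl]ethan-1-one
Conditions: Dess–Martin periodinane (1.3 equiv), CH2Cl2, 0 °C → rt
Reagents that add atoms: none
Why: Dess–Martin oxidation of a secondary benzylic alcohol under near-neutral conditions that should leave the prenyl olefin, the silyl ether and the C–Cl bond untouched.

**Step 7**
Reactants: 2 2-hydroxy-4,6-bis(methoxymethoxy)benzaldehyde; 12 2-chloro-1-[2,4-dimethoxy-3-(3-methylbut-2-en-1-yl)-5-(triisopropylsilyloxy)phenyl]ethan-1-one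
Product: 13 2-{2-[2,4-dimethoxy-3-(3-methylbut-2-en-1-yl)-5-(triisopropylsilyloxy)phenyl]-2-oxoethoxy}-4,6-bis(methoxymethoxy)benzaldehyde
Conditions: K2CO3 (1.5 equiv), DMF, rt
Reagents that add atoms: none
Why: Williamson ether synthesis in which the phenoxide of 2 displaces the activated α-keto chloride by SN2; carbonate at room temperature should keep the intramolecular aldol of the product (Rap–Stoermer benzofuran formation) slow.

**Step 8**
Reactants: 13 2-{2-[2,4-dimethoxy-3-(3-methylbut-2-en-1-yl)-5-(triisopropylsilyloxy)phenyl]-2-oxoethoxy}-4,6-bis(methoxymethoxy)benzaldehyde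
Product: 15 (3S)-3-[2,4-dimethoxy-3-(3-methylbut-2-en-1-yl)-5-(triisopropylsilyloxy)phenyl]-3-hydroxy-5,7-bis(methoxymethoxy)chroman-4-one, via Breslow enaminol 14 (not isolated)
Conditions: (5aS,10bR)-2-(pentafluorophenyl)-5a,10b-dihydro-4H,6H-indeno[2,1-b][1,2,4]triazolo[4,3-d][1,4]oxazinium tetrafluoroborate (20 mol %), Et3N (15 mol %), toluene, rt, Ar
Reagents that add atoms: none
Why: The triazolylidene freed by Et3N adds to the formyl group of 13 and proton transfer gives enaminol 14, whose enol carbon (future C4) attacks the aryl ketone carbon (future C3) while the enol proton passes to the ketone oxygen; the adduct then expels the carbene and leaves the C4 ketone. The closest known reaction type is the carbene-catalysed enantioselective intramolecular crossed aldehyde–ketone benzoin cyclisation of 2-(2-oxoalkoxy)benzaldehydes to 3-hydroxychroman-4-ones. The dihydropyranone ring closes in the 6-exo-trig mode, the attacked C=O keeping its oxygen outside the new ring. C3 is set under catalyst control: the aminoindanol backbone blocks one face of the enaminol and the hydrogen-bonded OH···O=C transition state should present the Re face of the ketone, which gives 3S. The step needs carbene addition to the aldehyde and not the ketone (ketone adducts cannot form an enaminol and revert), and benzoin closure ahead of aldol closure, which is secured by an amine base too weak to enolise the α-aryloxy ketone, used in less than one equivalent per azolium in aprotic toluene. The MOM group on the oxygen ortho to the formyl group removes the OH···O=CH hydrogen bond that would deactivate the aldehyde and protonate the carbene.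

**Step 9**
Reactants: 15 (3S)-3-[2,4-dimethoxy-3-(3-methylbut-2-en-1-yl)-5-(triisopropylsilyloxy)phenyl]-3-hydroxy-5,7-bis(methoxymethoxy)chroman-4-one
Product: 16 (3S)-3-hydroxy-3-[5-hydroxy-2,4-dimethoxy-3-(3-methylbut-2-en-1-yl)phenyl]-5,7-bis(methoxymethoxy)chroman-4-one
Conditions: TBAF (1.1 equiv), AcOH (1.1 equiv), THF, 0 °C
Reagents that add atoms: none
Why: Fluoride cleavage of the aryl silyl ether, buffered with acetic acid so that the α-ketol is not exposed to base; MOM ethers are inert to fluoride.

**Step 10**
Reactants: 16 (3S)-3-hydroxy-3-[5-hydroxy-2,4-dimethoxy-3-(3-methylbut-2-en-1-yl)phenyl]-5,7-bis(methoxymethoxy)chroman-4-one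
Product: 17 sophonorol D, (3S)-3,5,7-trihydroxy-3-[5-hydroxy-2,4-dimethoxy-3-(3-methylbut-2-en-1-yl)phenyl]chroman-4-one
Conditions: 3 M aq HCl/MeOH (1:5), 45 °C
Reagents that add atoms: none
Why: Acid-catalysed transacetalisation of both MOM ethers to methanol; C3 has no hydrogen and cannot epimerise, ionisation of the tertiary alcohol is disfavoured by the adjacent carbonyl, and the prenyl group lies between two methoxy groups with no phenol available for cyclisation.

**Compound list**

1 | 2,4,6-trihydroxybenzaldehyde | O=Cc1c(O)cc(O)cc1O | starting material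
2 | 2-hydroxy-4,6-bis(methoxymethoxy)benzaldehyde | O=Cc1c(O)cc(OCOC)cc1OCOC | intermediate
3 | 2,4-dimethoxyphenol | COc1ccc(O)c(OC)c1 | starting material
4 | (2,4-dimethoxyphenoxy)triisopropylsilane | COc1ccc(O[Si](C(C)C)(C(C)C)C(C)C)c(OC)c1 | intermediate
5 | aryl iminium chloride, N-{[2,4-dimethoxy-5-(triisopropylsilyloxy)phenyl]methylidene}-N-methylmethanaminium chloride (not isolated; counter-ion written as chloride) | C[N+](C)=Cc1cc(O[Si](C(C)C)(C(C)C)C(C)C)c(OC)cc1OC.[Cl-] | intermediate
6 | 2,4-dimethoxy-5-(triisopropylsilyloxy)benzaldehyde | O=Cc1cc(O[Si](C(C)C)(C(C)C)C(C)C)c(OC)cc1OC | intermediate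
7 | lithium amino alkoxide, lithium [2,4-dimethoxy-5-(triisopropylsilyloxy)phenyl](4-methylpiperazin-1-yl)methanolate, racemic (not isolated) | CN1CCN(CC1)C(O[Li])c1cc(O[Si](C(C)C)(C(C)C)C(C)C)c(OC)cc1OC | intermediate
8 | 3-lithio amino alkoxide, compound 7 lithiated at the ring carbon between the two methoxy groups (not isolated) | CN1CCN(CC1)C(O[Li])c1cc(O[Si](C(C)C)(C(C)C)C(C)C)c(OC)c([Li])c1OC | intermediate
9 | 3-prenyl amino alkoxide, compound 7 bearing 3-methylbut-2-en-1-yl between the two methoxy groups (not isolated) | CN1CCN(CC1)C(O[Li])c1cc(O[Si](C(C)C)(C(C)C)C(C)C)c(OC)c(CC=C(C)C)c1OC | intermediate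
10 | 2,4-dimethoxy-3-(3-methylbut-2-en-1-yl)-5-(triisopropylsilyloxy)benzaldehyde | O=Cc1cc(O[Si](C(C)C)(C(C)C)C(C)C)c(OC)c(CC=C(C)C)c1OC | intermediate
11 | rac-2-chloro-1-[2,4-dimethoxy-3-(3-methylbut-2-en-1-yl)-5-(triisopropylsilyloxy)phenyl]ethan-1-ol | OC(CCl)c1cc(O[Si](C(C)C)(C(C)C)C(C)C)c(OC)c(CC=C(C)C)c1OC | intermediate
12 | 2-chloro-1-[2,4-dimethoxy-3-(3-methylbut-2-en-1-yl)-5-(triisopropylsilyloxy)phenyl]ethan-1-one | O=C(CCl)c1cc(O[Si](C(C)C)(C(C)C)C(C)C)c(OC)c(CC=C(C)C)c1OC | intermediate
13 | 2-{2-[2,4-dimethoxy-3-(3-methylbut-2-en-1-yl)-5-(triisopropylsilyloxy)phenyl]-2-oxoethoxy}-4,6-bis(methoxymethoxy)benzaldehyde | O=Cc1c(OCC(=O)c2cc(O[Si](C(C)C)(C(C)C)C(C)C)c(OC)c(CC=C(C)C)c2OC)cc(OCOC)cc1OCOC | intermediate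
14 | Breslow enaminol, the enol formed from the formyl carbon of 13 and C3 of the (5aS,10bR)-triazolylidene, enol geometry open (not isolated) | OC(=C1N(c2c(F)c(F)c(F)c(F)c2F)N=C3N1[C@H]4[C@@H](OC3)Cc5ccccc54)c6c(OCC(=O)c7cc(O[Si](C(C)C)(C(C)C)C(C)C)c(OC)c(CC=C(C)C)c7OC)cc(OCOC)cc6OCOC | intermediate
15 | (3S)-3-[2,4-dimethoxy-3-(3-methylbut-2-en-1-yl)-5-(triisopropylsilyloxy)phenyl]-3-hydroxy-5,7-bis(methoxymethoxy)chroman-4-one | COc1c(O[Si](C(C)C)(C(C)C)C(C)C)cc([C@]2(O)COc3cc(OCOC)cc(OCOC)c3C2=O)c(OC)c1CC=C(C)C | intermediate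
16 | (3S)-3-hydroxy-3-[5-hydroxy-2,4-dimethoxy-3-(3-methylbut-2-en-1-yl)phenyl]-5,7-bis(methoxymethoxy)chroman-4-one | COc1c(O)cc([C@]2(O)COc3cc(OCOC)cc(OCOC)c3C2=O)c(OC)c1CC=C(C)C | intermediate
17 | sophonorol D, (3S)-3,5,7-trihydroxy-3-[5-hydroxy-2,4-dimethoxy-3-(3-methylbut-2-en-1-yl)phenyl]chroman-4-one | COc1c(O)cc([C@]2(O)COc3cc(O)cc(O)c3C2=O)c(OC)c1CC=C(C)C | target

**Step count and risks**

Total steps: 10. Longest linear sequence: 9 steps (steps 2–10, from 2,4-dimethoxyphenol).

Steps most likely to fail:

1. Step 8. The facial discrimination at the ketone may be poor. Both ketone substituents lie near the catalyst, and the aldehyde carries two ortho oxygen substituents, so a bulky chiral carbene may engage slowly or in an unselective geometry. Fallback: setting out from 13, the ring is closed with a small achiral azolium salt (a simple thiazolium salt with Et3N, toluene) to the racemic ketol F1. The tertiary hydroxyl of F1 is then removed by SmI2 (THF/MeOH, −78 °C, reductive cleavage of the α-heteroatom of a ketone) to give the racemic isoflavanone F2. Oxygen is put back under reagent control by asymmetric enolate hydroxylation: KHMDS, THF, −78 °C, then the enantiomer of (camphorsulfonyl)oxaziridine that delivers oxygen to the enolate face giving 3S. The fallback rejoins the route at 15. It still relies on a carbene ring closure and so does not cover a failure of the closure itself.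

2. Step 4. Metalation may go to the wrong ring position (the CH between the amino alkoxide and OTIPS), or may be incomplete under the excess of butyllithium. Fallback: setting out from 4, the silyl ether itself is lithiated between its two methoxy groups (n-BuLi, TMEDA, THF, 0 °C) to the aryllithium F3. F3 is allylated (CuBr·SMe2 cat., prenyl bromide) to the prenyl arene F4. F4 is then formylated para to the hindered methoxy group under Vilsmeier–Haack conditions (POCl3, DMF) through the iminium salt F5, and aqueous NaOAc returns the route at 10.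

3. Step 7. The product, an enolisable ketone tethered to an aldehyde, may undergo base-mediated intramolecular aldol condensation to a benzofuran while the hindered, hydrogen-bonded phenol alkylates slowly. Fallback: setting out from chlorohydrin 11 and phenol 2, K2CO3 in DMF at 60 °C should close 11 to the epoxide F6 in the flask. The phenoxide of 2 opens F6 at its CH2 carbon to the hydroxy ether F7, which has no enolisable ketone. Dess–Martin oxidation of the secondary alcohol of F7 then gives 13, where the route is rejoined.

**Further compounds**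

F1 | step 8 | racemic 3-[2,4-dimethoxy-3-(3-methylbut-2-en-1-yl)-5-(triisopropylsilyloxy)phenyl]-3-hydroxy-5,7-bis(methoxymethoxy)chroman-4-one | COc1c(O[Si](C(C)C)(C(C)C)C(C)C)cc(C2(O)COc3cc(OCOC)cc(OCOC)c3C2=O)c(OC)c1CC=C(C)C
F2 | step 8 | racemic 3-[2,4-dimethoxy-3-(3-methylbut-2-en-1-yl)-5-(triisopropylsilyloxy)phenyl]-5,7-bis(methoxymethoxy)chroman-4-one | COc1c(O[Si](C(C)C)(C(C)C)C(C)C)cc(C2COc3cc(OCOC)cc(OCOC)c3C2=O)c(OC)c1CC=C(C)C
F3 | step 4 | [2,6-dimethoxy-3-(triisopropylsilyloxy)phenyl]lithium | COc1ccc(O[Si](C(C)C)(C(C)C)C(C)C)c(OC)c1[Li]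
F4 | step 4 | [2,4-dimethoxy-3-(3-methylbut-2-en-1-yl)phenoxy]triisopropylsilane | COc1ccc(O[Si](C(C)C)(C(C)C)C(C)C)c(OC)c1CC=C(C)C
F5 | step 4 | N-{[2,4-dimethoxy-3-(3-methylbut-2-en-1-yl)-5-(triisopropylsilyloxy)phenyl]methylidene}-N-methylmethanaminium chloride | C[N+](C)=Cc1cc(O[Si](C(C)C)(C(C)C)C(C)C)c(OC)c(CC=C(C)C)c1OC.[Cl-]
F6 | step 7 | rac-2-[2,4-dimethoxy-3-(3-methylbut-2-en-1-yl)-5-(triisopropylsilyloxy)phenyl]oxirane | C1OC1c1cc(O[Si](C(C)C)(C(C)C)C(C)C)c(OC)c(CC=C(C)C)c1OC
F7 | step 7 | rac-2-{2-[2,4-dimethoxy-3-(3-methylbut-2-en-1-yl)-5-(triisopropylsilyloxy)phenyl]-2-hydroxyethoxy}-4,6-bis(methoxymethoxy)benzaldehyde | O=Cc1c(OCC(O)c2cc(O[Si](C(C)C)(C(C)C)C(C)C)c(OC)c(CC=C(C)C)c2OC)cc(OCOC)cc1OCOC
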